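**Assumption:** germacrane numbering is used for every compound (C7 carries the isopropenyl group, C3/C8/C9 the angelate/senecioate/acetate, and the carvone ring supplies C3–C8); β is the face of the C7 isopropenyl group in the flat ring drawing, α the opposite face.

## Retrosynthetic overview

1. Target ⇐ C9 acetylation ⇐ hydroxyl-directed 1,10-epoxidation ⇐ C3 angelate (Mitsunobu inversion) and C8 senecioate on a (1(10)Z)-4,5-epoxygermacra-1(10),11-dien-3-one.
2. Ten-membered ring ⇐ C2–C3 bond by electroreductive transfer of an allyl terminus onto the carbonyl of a seven-membered lactone; the lactone tether fixes the Z alkene and releases the C8 hydroxyl.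
3. Lactone ⇐ Baeyer–Villiger insertion of oxygen into C3–C8 of a cyclohexanone, with retention at C8.
4. C8–C9 bond ⇐ syn-aldol of the enolate of trans-carvone oxide with commercial (E)-4-acetoxy-2-methylbut-2-enal; 4,5-epoxide ⇐ (S)-carvone.
5. Ring order: cyclohexanone (carvone) → seven-membered lactone → cyclodecene; the 4,5-epoxide is made first and the 1,10-epoxide last.

## Route

Step 1
Reactants: 1 (S)-(+)-carvone
Product: 2 trans-carvone oxide (1S,4S,6S)-1-methyl-4-(prop-1-en-2-yl)-7-oxabicyclo[4.1.0]heptan-2-one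
Conditions: 30% H2O2, NaOH (0.3 equiv), MeOH, 0 °C
Reagents that add atoms: hydrogen peroxide, OO
Why: Weitz–Scheffer nucleophilic epoxidation; hydroperoxide adds to the enone face anti to the isopropenyl group, so C4 and C5 are set as the 4α,5α-epoxide trans to C7.

Step 2
Reactants: 2 trans-carvone oxide; 3 (E)-4-acetoxy-2-methylbut-2-enal
Product: 6 8α-[(1S,2E)-4-acetoxy-1-hydroxy-2-methylbut-2-enyl]-trans-carvone oxide (8S,9S; syn-aldol), via lithium enolate 4 (not isolated), via chlorozirconocene enolate 5 (not isolated)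
Conditions: LiN(iPr)2, THF, −78 °C; (C5H5)2ZrCl2, −78 → −40 °C; then 3, −78 °C; aq NH4Cl
Reagents that add atoms: none
Why: Zirconium-enolate aldol addition, which gives syn (erythro) aldols whatever the enolate geometry; the aldehyde approaches C8 anti to the adjacent isopropenyl group, so C8 (chain trans to isopropenyl) and C9 are both controlled by C7.

Step 3
Reactants: 6 syn-aldol
Product: 7 C9 triethylsilyl ether of 6
Conditions: Et3SiOTf, 2,6-lutidine, CH2Cl2, −78 °C
Reagents that add atoms: triethylsilyl trifluoromethanesulfonate, CC[Si](CC)(CC)OS(=O)(=O)C(F)(F)F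
Why: Standard silylation; it masks the C9 hydroxyl so that C8 and C9 oxygens stay differentiated and C9–O is a poor leaving group in step 5.

Step 4
Reactants: 7 silyl ether ketone
Product: 8 seven-membered lactone (oxygen inserted between C3 and C8; 3,8-dioxabicyclo[5.1.0]octan-2-one core; C8 chain trans to isopropenyl)
Conditions: Me3SiOOSiMe3, Me3SiOTf (10 mol%), CH2Cl2, −78 → −30 °C
Reagents that add atoms: bis(trimethylsilyl) peroxide, C[Si](C)(C)OO[Si](C)(C)C
Why: Baeyer–Villiger oxidation through a silylated Criegee adduct; the secondary C8 migrates in preference to the oxiranyl C4 with retention, which puts the C8 oxygen in place without a new stereochemical event, and the silyl peroxide leaves the C=C bonds untouched.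

Step 5
Reactants: 8 lactone allylic acetate
Product: 10 (1(10)Z)-4α,5α-epoxy-8β-hydroxy-9β-(triethylsilyloxy)germacra-1(10),11-dien-3-one (in equilibrium with its transannular hemiketal), via zinc hemiketalate 9 (not isolated)
Conditions: NiBr2(2,2'-bipyridine) (10 mol%), zinc anode, nickel-foam cathode, nBu4NBF4, DMF, 5 mA cm−2, 2.2 F mol−1, 20 °C; aq NH4Cl
Reagents that add atoms: none
Why: Proposed new method: cathodically generated zerovalent nickel ionises the primary allylic acetate, divalent zinc from the anode takes over the allyl group, and the fluxional allylzinc (zinc on C10) adds through its CH2 terminus C2 to the lactone carbonyl C3 in an SE2′ chair that the C8–O–C3 tether can only close with C9 and C2 cis, so the C2–C3 bond, the ten-membered carbocycle and the (Z)-C1=C10 alkene form together, and the bridged zinc hemiketalate 9 (which shields the new ketone from further addition or reduction) opens on work-up to free the C8 hydroxyl; attack through C10 would join two fully substituted carbons in a five-membered ring and is disfavoured; closest known reactions are the nickel-catalysed electroreductive allylation of ketones and aldehydes with allylic acetates at a zinc anode and the samarium- or zinc-mediated intramolecular nucleophilic acyl substitution (Barbier type) of halo-substituted lactones.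

Step 6
Reactants: 10 hydroxy ketone
Product: 11 (1(10)Z)-4α,5α-epoxy-8β-(3-methylbut-2-enoyloxy)-9β-(triethylsilyloxy)germacra-1(10),11-dien-3-one
Conditions: 3-methylbut-2-enoyl chloride, pyridine, DMAP (cat.), CH2Cl2, 0 → 20 °C
Reagents that add atoms: 3-methylbut-2-enoyl chloride (senecioyl chloride), CC(C)=CC(=O)Cl
Why: Acylation of the only free secondary hydroxyl (the open hydroxy-ketone tautomer is drained from the hemiketal equilibrium); pyridine without a trialkylamine avoids ketene-type deconjugation of the senecioate.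

Step 7
Reactants: 11 senecioate ketone
Product: 12 (1(10)Z)-4α,5α-epoxy-3α-hydroxy-8β-(3-methylbut-2-enoyloxy)-9β-(triethylsilyloxy)germacra-1(10),11-diene (3R; erythro epoxy alcohol)
Conditions: Zn(BH4)2, Et2O, −30 °C
Reagents that add atoms: none
Why: Chelation-controlled reduction of an α,β-epoxy ketone; zinc bridges the carbonyl and epoxide oxygens and hydride adds from the face opposite the epoxide carbon C5, giving the erythro (3α) alcohol, while esters and the silyl ether are inert.

Step 8
Reactants: 12 3α-alcohol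
Product: 13 (1(10)Z)-3β-angeloyloxy-4α,5α-epoxy-8β-(3-methylbut-2-enoyloxy)-9β-(triethylsilyloxy)germacra-1(10),11-diene (3S)
Conditions: angelic acid, PPh3, DIAD, toluene, 0 → 20 °C
Reagents that add atoms: (Z)-2-methylbut-2-enoic acid (angelic acid), C/C=C(/C)C(=O)O
Why: Mitsunobu esterification; SN2 displacement of the oxyphosphonium by angelate inverts C3 to the required 3β (threo) configuration, and the neutral conditions keep the (Z)-geometry of the angelate.

Step 9
Reactants: 13 angelate silyl ether
Product: 14 (1(10)Z)-3β-angeloyloxy-4α,5α-epoxy-9β-hydroxy-8β-(3-methylbut-2-enoyloxy)germacra-1(10),11-diene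
Conditions: HF·pyridine, pyridine, THF, 0 → 20 °C
Reagents that add atoms: none
Why: Fluoride-mediated desilylation under weakly acidic buffered conditions, which avoids 1,2-acyl migration from O8 to O9 and leaves the trisubstituted epoxide and the esters intact.

Step 10
Reactants: 14 allylic alcohol
Product: 15 3β-angeloyloxy-1β,10β:4α,5α-diepoxy-9β-hydroxy-8β-(3-methylbut-2-enoyloxy)germacr-11-ene
Conditions: VO(acac)2 (5 mol%), tBuOOH (1.1 equiv), CH2Cl2, 0 °C
Reagents that add atoms: tert-butyl hydroperoxide, CC(C)(C)OO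
Why: Hydroxyl-directed vanadium epoxidation; the C9 vanadate delivers oxygen to the alkene face syn to the C9–O bond (cis/erythro, as with medium-ring cycloalkenols and favoured by the C10 methyl group), setting C1 and C10, while the isopropenyl group and the two enoate double bonds react far more slowly.

Step 11
Reactants: 15 diepoxy alcohol
Product: 16 target, (1R,3S,4S,5S,7R,8S,9S,10R)-9-acetoxy-3-angeloyloxy-1,10:4,5-diepoxy-8-(3-methylbut-2-enoyloxy)germacr-11-ene
Conditions: Ac2O, pyridine, DMAP (cat.), CH2Cl2, 20 °C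
Reagents that add atoms: acetic anhydride, CC(=O)OC(C)=O
Why: Standard acetylation of the remaining secondary hydroxyl; no stereocentre is touched.

## Compound list

1 | (S)-(+)-carvone | C=C(C)[C@H]1CC=C(C)C(=O)C1 | starting material
2 | trans-carvone oxide, (1S,4S,6S)-1-methyl-4-(prop-1-en-2-yl)-7-oxabicyclo[4.1.0]heptan-2-one | C=C(C)[C@H]1C[C@@H]2O[C@]2(C)C(=O)C1 | intermediate
3 | (E)-4-acetoxy-2-methylbut-2-enal | CC(=O)OC/C=C(\C)C=O | starting material
4 | lithium enolate of 2 (C3–O–Li, C3=C8) | C=C(C)[C@H]1C[C@@H]2O[C@]2(C)C(O[Li])=C1 | intermediate (not isolated)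
5 | chlorobis(cyclopentadienyl)zirconium enolate of 2 | C=C(C)[C@H]1C[C@@H]2O[C@]2(C)C(O[Zr](Cl)(C3C=CC=C3)C3C=CC=C3)=C1 | intermediate (not isolated)
6 | syn-aldol: trans-carvone oxide with the (1S,2E)-4-acetoxy-1-hydroxy-2-methylbut-2-enyl chain at C8, trans to isopropenyl (8S,9S) | C=C(C)[C@H]1C[C@@H]2O[C@]2(C)C(=O)[C@@H]1[C@H](O)/C(C)=C/COC(C)=O | intermediate
7 | C9 triethylsilyl ether of 6 | C=C(C)[C@H]1C[C@@H]2O[C@]2(C)C(=O)[C@@H]1[C@H](O[Si](CC)(CC)CC)/C(C)=C/COC(C)=O | intermediate
8 | seven-membered lactone (O between C3 and C8; 4α,5α-epoxide; C8 chain trans to isopropenyl) | C=C(C)[C@H]1C[C@@H]2O[C@]2(C)C(=O)O[C@@H]1[C@H](O[Si](CC)(CC)CC)/C(C)=C/COC(C)=O | intermediate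
9 | acetoxyzinc salt of the bridged hemiketal (oxygen bridging C3 and C8 of the new ten-membered ring) | C=C(C)[C@H]1C[C@@H]2O[C@]2(C)[C@]3(O[Zn]OC(C)=O)C/C=C(C)\[C@@H](O[Si](CC)(CC)CC)[C@H]1O3 | intermediate (not isolated)
10 | (1(10)Z)-4α,5α-epoxy-8β-hydroxy-9β-(triethylsilyloxy)germacra-1(10),11-dien-3-one | C=C(C)[C@H]1C[C@@H]2O[C@]2(C)C(=O)C/C=C(C)\[C@@H](O[Si](CC)(CC)CC)[C@H]1O | intermediate
11 | 8β-senecioate of 10 | C=C(C)[C@H]1C[C@@H]2O[C@]2(C)C(=O)C/C=C(C)\[C@@H](O[Si](CC)(CC)CC)[C@H]1OC(=O)C=C(C)C | intermediate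
12 | 3α-alcohol (3R, erythro to the 4,5-epoxide) | C=C(C)[C@H]1C[C@@H]2O[C@]2(C)[C@H](O)C/C=C(C)\[C@@H](O[Si](CC)(CC)CC)[C@H]1OC(=O)C=C(C)C | intermediate
13 | 3β-angelate (3S) 8β-senecioate 9β-triethylsilyl ether | C=C(C)[C@H]1C[C@@H]2O[C@]2(C)[C@@H](OC(=O)/C(C)=C\C)C/C=C(C)\[C@@H](O[Si](CC)(CC)CC)[C@H]1OC(=O)C=C(C)C | intermediate
14 | 9β-alcohol (3β-angelate, 8β-senecioate, 1(10)Z alkene) | C=C(C)[C@H]1C[C@@H]2O[C@]2(C)[C@@H](OC(=O)/C(C)=C\C)C/C=C(C)\[C@@H](O)[C@H]1OC(=O)C=C(C)C | intermediate
15 | 1β,10β:4α,5α-diepoxy-9β-alcohol | C=C(C)[C@H]1C[C@@H]2O[C@]2(C)[C@@H](OC(=O)/C(C)=C\C)C[C@H]2O[C@@]2(C)[C@@H](O)[C@H]1OC(=O)C=C(C)C | intermediate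
16 | CNP0276917.1, (1R,3S,4S,5S,7R,8S,9S,10R)-9-acetoxy-3-angeloyloxy-1,10:4,5-diepoxy-8-(3-methylbut-2-enoyloxy)germacr-11-ene | C=C(C)[C@H]1C[C@@H]2O[C@]2(C)[C@@H](OC(=O)/C(C)=C\C)C[C@H]2O[C@@]2(C)[C@@H](OC(C)=O)[C@H]1OC(=O)C=C(C)C | target

## Step count and risks

Total step count: 11. Longest linear sequence: 11 steps from (S)-carvone (1); aldehyde 3 and all acyl donors are purchased.

The three steps most likely to fail:

**Step 5 (the new electroreductive ring expansion).** Risks are simple reduction of the allyl unit, attack through C10, or no addition to the hindered lactone carbonyl. The fallback sets out from lactone 8 and returns at hydroxy ketone 10, using stoichiometric Barbier chemistry on a halide instead of nickel electrocatalysis on the acetate. Mg(OMe)2 in MeOH at 0 °C removes the primary allylic acetate to give the allylic alcohol F1. CBr4/PPh3 (Appel reaction) converts it into the allylic bromide F2. Activated zinc dust in THF then forms the allylzinc bromide, which adds intramolecularly to the lactone carbonyl (the known allylzinc addition to esters and lactones); aqueous work-up gives 10.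

**Step 4 (Baeyer–Villiger oxidation of a hindered epoxy ketone in the presence of two electron-rich alkenes).** Risks are a slow reaction, oxiranyl migration, or Lewis-acid damage. The fallback sets out from ketone 7 and returns at lactone 8, replacing oxygen insertion by cleavage, reduction and relactonisation. KN(SiMe3)2 followed by 2-(phenylsulfonyl)-3-phenyloxaziridine hydroxylates C8 to the α-ketol F3. Pb(OAc)4 in MeOH cleaves the C3–C8 bond to the methyl ester C8-ketone F4. HF·pyridine frees the C9 hydroxyl to give the α-hydroxy ketone F5. Zn(BH4)2 reduces C8 under chelation control to the anti-diol F6 (8S). nBu2SnO-catalysed lactonisation in toluene closes the seven-membered lactone F7, and Et3SiOTf/2,6-lutidine silylates C9 to give 8.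

**Step 8 (Mitsunobu inversion at a carbinol next to a quaternary epoxide carbon).** Risks are sluggish SN2 displacement or elimination. The fallback sets out from ketone 11 and returns at angelate 13, setting C3 in the reduction instead of by inversion. LiBH(sBu)3 in THF at −78 °C (non-chelating, attacking the face remote from the transannular C8 ester) gives the 3β-alcohol F8. This is esterified with retention using angelic acid activated as its 2,4,6-trichlorobenzoic mixed anhydride (Yamaguchi conditions, Et3N then DMAP, toluene, 20 °C) to give 13.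

Further compounds

F1 | step 5 | lactone 8 with the primary allylic acetate cleaved to the allylic alcohol | C=C(C)[C@H]1C[C@@H]2O[C@]2(C)C(=O)O[C@@H]1[C@H](O[Si](CC)(CC)CC)/C(C)=C/CO
F2 | step 5 | corresponding primary allylic bromide | C=C(C)[C@H]1C[C@@H]2O[C@]2(C)C(=O)O[C@@H]1[C@H](O[Si](CC)(CC)CC)/C(C)=C/CBr
F3 | step 4 | C8 tertiary α-ketol of 7 (hydroxyl trans to isopropenyl; this centre is lost in the next operation) | C=C(C)[C@H]1C[C@@H]2O[C@]2(C)C(=O)[C@@]1(O)[C@H](O[Si](CC)(CC)CC)/C(C)=C/COC(C)=O
F4 | step 4 | seco compound: C3 methyl glycidate, C8 ketone, C9 triethylsilyl ether | C=C(C)[C@@H](C[C@@H]1O[C@]1(C)C(=O)OC)C(=O)[C@H](O[Si](CC)(CC)CC)/C(C)=C/COC(C)=O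
F5 | step 4 | seco α-hydroxy ketone (C9 hydroxyl free) | C=C(C)[C@@H](C[C@@H]1O[C@]1(C)C(=O)OC)C(=O)[C@H](O)/C(C)=C/COC(C)=O
F6 | step 4 | seco 8,9-anti-diol methyl ester | C=C(C)[C@@H](C[C@@H]1O[C@]1(C)C(=O)OC)[C@H](O)[C@H](O)/C(C)=C/COC(C)=O
F7 | step 4 | seven-membered lactone with free C9 hydroxyl (desilyl 8) | C=C(C)[C@H]1C[C@@H]2O[C@]2(C)C(=O)O[C@@H]1[C@H](O)/C(C)=C/COC(C)=O
F8 | step 8 | 3β-alcohol (3S epimer of 12) | C=C(C)[C@H]1C[C@@H]2O[C@]2(C)[C@@H](O)C/C=C(C)\[C@@H](O[Si](CC)(CC)CC)[C@H]1OC(=O)C=C(C)C
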